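The runs were computed with constants of no real substance; the scatter is artificial.

Try to make product and starting material add up to the charge in the amber run, and it cannot be done: at 6.00 h they leave a gap of 3.2 percentage points, against a scatter of 0.3 points per reading.

| setting | amber | west | east | south-west | south-east |
|---|---|---|---|---|---|
| starting material | 20 mM | 20 mM | 20 mM | 20 mM | 20 mM |
| protic impurity | 3.1 mM | 4.00 mM | 6.00 mM | 10.0 mM | 15.0 mM |
| enzyme | 0.02 mol% | 0.02 mol% | 0.02 mol% | 0.02 mol% | 0.02 mol% |
| remark | run made earlier |  |  |  |  |
| time |  | 6.0 h | 6.0 h | 6.0 h | 6.0 h |

- amber (time / h: product / %, starting material / %): 0.500: 87.0, 12.3; 0.833: 90.0, 9.5; 1.33: 91.3, 7.2; 2.00: 91.8, 5.6; 4.00: 93.9, 4.4; 6.00: 94.2, 2.6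

(each reading ± 0.3 percentage points)

- "hardly changes" means that all values lie within two and a half points (for a concentration: within two and a half percent of the largest)
- no earlier run changes the charge of protic impurity; that part of a forecast is a guess

* amount of product at the end, in percent of the starting material charged for west, east, south-west, south-east, in this order
* how the row runs (falls, then rises / rises, then falls / rises all the way / falls all the way / hardly changes)

Read the starting-material column first, with A its concentration. From 0.500 h to 2.00 h time grows by a factor 4.00 and A falls by 2.20, close to the square root 2.00. A rate proportional to the cube of A gives that square-root fall, so take the product step as kA·A·A, with k holding the enzyme frozen.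

From 2.00 h to 6.00 h the same law asks for 1.73, but the column gives 2.15, so something else draws on A in the tail.

Now read the columns against each other. The gap is 0.7 points at 0.500 h and 3.2 points at 6.00 h, so read it as a second sink of A that widens along the run.

My guess, since amber has one impurity charge, is a rate qIA, with I the protic impurity frozen at its charge: a pseudo-first-order loss of A. The two rates are equal at A* = √(qI/k). With A* far below the charge A₀, and with the enzyme and A₀ held fixed, the share that never becomes product is a fixed multiple of A*, so it grows as the square root of I.

Define the loss number L as the share not turned into product, divided by √(I/A₀). Taking the product reading of amber at 6.00 h as its end value, amber reads L = 14.7%.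

My row is then 93.4%, 91.9%, 89.6% and 87.2%, falling all the way.

The forecast gives 91%, 85%, 72% and 59%, shape falls all the way, on the ground that “the impurity is the obvious killer”, and in south-east it stands lower than mine.

The flask gives 94.0%, 92.9%, 91.1% and 89.1%, shape falls all the way.

    starting material + protic impurity → quenched substrate (k = 0.380 M⁻¹ min⁻¹)
    starting material + enzyme → product + enzyme, rate k2*[starting material]^3*[enzyme]/(1 + ([starting material]/Kh2)^3) (27.0 mM, k = 1.10 × 10⁷ M⁻³ s⁻¹)

In west, half of the product step's turnover up to 6.0 h is done by 1.40 min, and half of the quenching step's by 1.29 h, far later. At 6.00 h in west the product step uses starting material at 0.65 of the rate of the quenching step, a ratio below one, so A stands under A* there. Worked back from the flask, L is 13.4% in west and 12.6% in south-east, against 14.7% read from amber.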